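The runs stem from a simulated flask for substances that don't exist, and the scatter is random.

If you take over this bench, the flask is the one named so below; I wanted what it held at the asked time.

the same everywhere: X 2.64 M

| charge | L | Q | remark | time |
|---|---|---|---|---|
| ash | 0.66 M (in portions, 4) | 2.3 mM | run made earlier; portions every 2.0 h |  |
| alder | 0.66 M (in portions, 4) | 9.2 mM | run made earlier; portions every 2.0 h |  |
| cedar | 0.99 M (in portions, 4) | 4.6 mM | run made earlier; portions every 2.0 h |  |
| flask | 0.66 M (in portions, 4) | 4.6 mM | the portions of L follow each other after 2.0 h, the first at the start | 40 h |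

- ash (time / h: G / %, L / %): 6.00: 29, 38; 15.0: 44, 35; 30.0: 45, 26; 50.0: 45, 15
- alder (time / h: G / %, L / %): 12.0: 58, 24; 25.0: 65, 19; 40.0: 67, 15; 50.0: 69, 10
- cedar (time / h: G / %, L / %): 6.00: 28, 38; 15.0: 42, 28; 30.0: 43, 17; 50.0: 42, 11

(each reading ± 1.5 percentage points)

- in percentages every species weighs as the L in it: one Z counts as two

* how much G the flask holds at 40 h, in percent of the L charged
* how much L the flask holds at 40 h, in percent of the L charged
* how much Z the flask holds at 40 h, in percent of the L charged
* concentration of X at 40 h, in M

1. In the ash run, G stood at 44% at 15.0 h and 45% at 50.0 h, while L fell from 35% to 15%. So I expected G to level off and L to keep falling.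

2. By their last readings, ash gave 129 G per Q charged and alder, with more Q, gave 49.5.

3. The flask's cQ lay halfway by ratio between those runs, so I took the count halfway by ratio too: 79.9 turnovers, moles of G made per mole of Q charged (the turnover number). That meant 55.7% G.

4. Don't raise the L charge. Cedar, with 0.99 M of L and the flask's cQ, gave 90.4 turnovers by its last reading, more than my 79.9, yet its G stood at 42% at 50.0 h, less than my 55.7%.

5. The forecast said G 56% (52% to 60%), L 16.5% (13.5% to 20%), Z 27.5% (22% to 33%) and cX 2.24 M (2.05 M to 2.3 M), on the ground that “G stops once the initiator dies”.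

6. The flask gave G 57.6%, L 15.9%, Z 25.1% and cX 2.26 M.

    Q → 2 J (k = 7.66 × 10⁻⁵ /s)
    L + J → E (k = 634 /M/s)
    X + E ⇌ G + J (K = 0.164, k = 78.0 /M/s)
    2 E → D (k = 1.90 × 10⁷ /M/s)
    2 L → Z (k = 1.74 × 10⁻⁵ /M/s)

The flask's G came to 82.6 turnovers, against my 79.9. The count ended there partly because E, the chain carrier, paired off to D and partly because G + J went back to X + E: the same run gave 99.1% G with the pairing struck out and 93.0% with the way back struck out. The neighbour with 1.7 M of L and the same Q made 106 turnovers, 1.33 times my count, and held 28.6% G.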